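The route cuts the C4–C4a bond of the lower flavan unit, so that its pyran ring (O1, C2, C3, C4, C4a, C8a) is the last ring closed. A gold-catalysed intramolecular Friedel–Crafts attack of the lower ring A on a terminal epoxide forms this bond, closes the ring and unveils the C3 hydroxyl in one operation; the 2,3-cis relationship is already stored in a threo aryl ether epoxide. The step exploits C4a of the lower ring A: it is the only free position ortho to O1, because C8 carries the biaryl bond, and the oxygens at C5 and C7 activate it. The precursor is an (−)-epicatechin-derived 6'-aryl compound made by Suzuki coupling.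

Key step: step 11

Remark on numbering: flavan numbering is used for both units; "upper" is the unit whose ring B carries the biaryl bond at C6', "lower" is the unit bonded through C8 of its ring A.
Assumption: the C6'–C8 biaryl axis bears no stereodescriptor in the target and is treated as configurationally undefined, so no atropisomer control is attempted. Compounds 1, 8 and 10 are taken as commercial.

Step 1
Reactants: 1 (−)-epicatechin
Product: 2 3',4'-O-(diphenylmethylene)epicatechin
Conditions: Ph2CCl2 (1.3 equiv), K2CO3 (3 equiv), MeCN, rt, Ar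
Reagents that add atoms: dichlorodiphenylmethane ClC(Cl)(c1ccccc1)c1ccccc1
Why: Ketalisation with a gem-dichloride, in which only the vicinal 3',4'-diol of ring B can close a five-membered 1,3-benzodioxole, so the catechol is masked selectively and C2 and C3 are untouched.

Step 2
Reactants: 2 3',4'-O-(diphenylmethylene)epicatechin
Product: 3 3,5,7-tri-O-acetyl-3',4'-O-(diphenylmethylene)epicatechin
Conditions: Ac2O (5 equiv), pyridine, DMAP (cat.), rt
Reagents that add atoms: acetic anhydride CC(=O)OC(C)=O
Why: DMAP-catalysed O-acylation of all three hydroxyls turns the two ring A phenols into weakly donating acetoxy groups, which deactivates ring A toward electrophiles.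

Step 3
Reactants: 3 3,5,7-tri-O-acetyl-3',4'-O-(diphenylmethylene)epicatechin
Product: 4 3,5,7-tri-O-acetyl-6'-bromo-3',4'-O-(diphenylmethylene)epicatechin
Conditions: NBS (1.05 equiv), MeCN, 0 °C to rt, dark
Reagents that add atoms: N-bromosuccinimide O=C1CCC(=O)N1Br
Why: Electrophilic aromatic bromination should take place on the benzodioxole ring B, now the most electron-rich ring, para to O3' at the free C6', as in the bromination of piperonyl systems.

Step 4
Reactants: 4 3,5,7-tri-O-acetyl-6'-bromo-3',4'-O-(diphenylmethylene)epicatechin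
Product: 6 3,5,7-tri-O-benzyl-6'-bromo-3',4'-O-(diphenylmethylene)epicatechin, via bromo triol 5 (not isolated)
Conditions: K2CO3 (0.2 equiv), MeOH–THF, rt, Ar; concentrate; then NaH (4 equiv), BnBr (3.6 equiv), Bu4NI (cat.), DMF, 0 °C to rt
Reagents that add atoms: benzyl bromide BrCc1ccccc1
Why: Ester methanolysis followed by Williamson etherification exchanges the acetates for benzyl ethers that survive base, palladium catalysis and Lewis acid, and because ring B stays ketal-protected no quinone methide can form to epimerise C2.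

Step 5
Reactants: 6 3,5,7-tri-O-benzyl-6'-bromo-3',4'-O-(diphenylmethylene)epicatechin
Product: 7 3,5,7-tri-O-benzyl-3',4'-O-(diphenylmethylene)epicatechin-6'-boronic acid pinacol ester
Conditions: B2pin2 (1.5 equiv), PdCl2(dppf) (5 mol %), KOAc (3 equiv), 1,4-dioxane, 90 °C
Reagents that add atoms: bis(pinacolato)diboron CC1(C)OB(OC1(C)C)B1OC(C)(C)C(C)(C)O1
Why: Miyaura borylation of the aryl bromide under zerovalent palladium catalysis with the mild base KOAc, to which ethers, ketal and both stereocentres are inert.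

Step 6
Reactants: 8 3,5-bis(benzyloxy)phenol
Product: 9 3,5-bis(benzyloxy)-2-iodophenol
Conditions: NIS (1.0 equiv), CH2Cl2, 0 °C, dark
Reagents that add atoms: N-iodosuccinimide O=C1CCC(=O)N1I
Why: Electrophilic aromatic iodination should go ortho to the hydroxyl, because the two equivalent ortho positions are para to a benzyloxy group and less hindered than C4 between the two benzyloxy groups, with one equivalent of reagent holding it at the mono stage.

Step 7
Reactants: 10 3,4-bis(benzyloxy)benzaldehyde
Product: 11 rac-1-[3,4-bis(benzyloxy)phenyl]prop-2-en-1-ol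
Conditions: CH2=CHMgBr (1.2 equiv), THF, 0 °C; aq. NH4Cl
Reagents that add atoms: vinylmagnesium bromide C=C[Mg]Br
Why: Grignard 1,2-addition to the aldehyde gives the racemic aryl vinyl carbinol that the kinetic resolution needs.

Step 8
Reactants: 11 rac-1-[3,4-bis(benzyloxy)phenyl]prop-2-en-1-ol
Product: 12 (S)-[3,4-bis(benzyloxy)phenyl][(2R)-oxiran-2-yl]methanol (erythro)
Conditions: Ti(OiPr)4 (15 mol %), L-(+)-DIPT (20 mol %), t-BuOOH (0.6 equiv), 4 Å MS, CH2Cl2, −20 °C
Reagents that add atoms: tert-butyl hydroperoxide CC(C)(C)OO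
Why: Sharpless asymmetric epoxidation in its kinetic-resolution mode, in which L-(+)-DIPT fixes the face of oxygen transfer (R at the oxirane carbon) and the erythro-selective titanium-bound transition state lets only the (R)-enantiomer of 11 react fast, while the (S)-enantiomer of 11 stays unreacted and is separated.

Step 9
Reactants: 12 (S)-[3,4-bis(benzyloxy)phenyl][(2R)-oxiran-2-yl]methanol; 9 3,5-bis(benzyloxy)-2-iodophenol
Product: 13 (2R)-2-{(R)-[3,4-bis(benzyloxy)phenyl][3,5-bis(benzyloxy)-2-iodophenoxy]methyl}oxirane (threo)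
Conditions: PPh3 (1.5 equiv), DIAD (1.5 equiv), toluene, −20 °C to rt
Reagents that add atoms: none
Why: Mitsunobu reaction in which the acidic ortho-iodophenol displaces the activated benzylic hydroxyl by SN2 with inversion, turning the (S) carbinol into the (R) aryl ether (erythro to threo), with low temperature limiting ionisation of the electron-rich benzylic centre.

Step 10
Reactants: 13 (2R)-2-{(R)-[3,4-bis(benzyloxy)phenyl][3,5-bis(benzyloxy)-2-iodophenoxy]methyl}oxirane; 7 3,5,7-tri-O-benzyl-3',4'-O-(diphenylmethylene)epicatechin-6'-boronic acid pinacol ester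
Product: 14 (2R,3R)-3,5,7-tris(benzyloxy)-2-[6-(2,4-bis(benzyloxy)-6-{(R)-[3,4-bis(benzyloxy)phenyl][(2R)-oxiran-2-yl]methoxy}phenyl)-2,2-diphenyl-1,3-benzodioxol-5-yl]chromane
Conditions: Pd(OAc)2 (5 mol %), SPhos (10 mol %), K3PO4 (3 equiv), toluene–H2O (10:1), 80 °C
Reagents that add atoms: none
Why: Suzuki–Miyaura coupling with a biaryl phosphine ligand suited to tri-ortho-substituted biaryls, the aryl iodide reacting under mild aqueous base that should leave the epoxide and all four stereocentres intact.

Step 11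
Reactants: 14 the biaryl ether epoxide from step 10
Product: 15 (2R,3R)-5,7-bis(benzyloxy)-2-[3,4-bis(benzyloxy)phenyl]-8-{2,2-diphenyl-6-[(2R,3R)-3,5,7-tris(benzyloxy)chroman-2-yl]-1,3-benzodioxol-5-yl}chroman-3-ol
Conditions: AuCl3 (5 mol %), AgOSO2CF3 (15 mol %), 4 Å MS, ClCH2CH2Cl, 0 °C to rt, 5 mM
Reagents that add atoms: none
Why: The cationic trivalent gold Lewis acid formed from AuCl3 and AgOSO2CF3 binds the oxirane oxygen of 14, and C4a of the lower ring A (ortho to O1 and to the C5 oxygen, para to the C7 oxygen) attacks the terminal oxirane carbon C4 in an SN2-like Friedel–Crafts alkylation, after which rearomatisation and proton transfer release the C3 hydroxyl. The closest known reaction type is the intramolecular Friedel–Crafts epoxy–arene cyclisation of aryl glycidyl ethers to chroman-3-ols, which has been applied to flavan-3-ols. The pyran ring closes in the 6-endo-tet mode (endo with respect to the oxirane) through the new C4–C4a bond. No stereocentre is created, since C4 is not stereogenic and the C3–O and C2–O1 bonds are not touched, so the threo (R,R) ether epoxide is transcribed into the 2R,3R (2,3-cis) ring. The step needs 6-endo over 5-exo opening, secured by the inductively deactivating and hindering aryloxy-bearing C2 next to C3, and a single site on ring A, secured because C8 is blocked by the biaryl bond, whose bulk also turns the O1–C2 bond toward C4a. Ionisation of the benzylic C2–O1 bond and intermolecular attack by the upper ring A should be held back by the mild catalyst, the low temperature and the high dilution.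

Step 12
Reactants: 15 the protected dimer from step 11
Product: 16 target, (2R,3R)-2-(3,4-dihydroxyphenyl)-8-{4,5-dihydroxy-2-[(2R,3R)-3,5,7-trihydroxychroman-2-yl]phenyl}chromane-3,5,7-triol
Conditions: H2 (1 atm), Pd(OH)2/C, THF–MeOH (1:1), rt
Reagents that add atoms: none
Why: Catalytic hydrogenolysis cleaves the seven benzyl ethers and the diphenylmethylene ketal in one neutral operation, which avoids oxidation or epimerisation of the free polyphenol, while the benzylic C2–O1 bonds of both pyran rings are known to survive such conditions.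

Compound list
1 | (−)-epicatechin, (2R,3R)-2-(3,4-dihydroxyphenyl)chromane-3,5,7-triol | Oc1cc(O)c2c(c1)O[C@H](c1ccc(O)c(O)c1)[C@H](O)C2 | starting material
2 | 3',4'-O-(diphenylmethylene)epicatechin, (2R,3R)-2-(2,2-diphenyl-1,3-benzodioxol-5-yl)chromane-3,5,7-triol | Oc1cc(O)c2c(c1)O[C@H](c1ccc3OC(c4ccccc4)(c4ccccc4)Oc3c1)[C@H](O)C2 | intermediate
3 | 3,5,7-tri-O-acetyl-3',4'-O-(diphenylmethylene)epicatechin (2R,3R) | CC(=O)Oc1cc(OC(C)=O)c2c(c1)O[C@H](c1ccc3OC(c4ccccc4)(c4ccccc4)Oc3c1)[C@H](OC(C)=O)C2 | intermediate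
4 | 3,5,7-tri-O-acetyl-6'-bromo-3',4'-O-(diphenylmethylene)epicatechin (2R,3R; bromine on ring B ortho to the carbon bearing C2) | CC(=O)Oc1cc(OC(C)=O)c2c(c1)O[C@H](c1cc3OC(c4ccccc4)(c4ccccc4)Oc3cc1Br)[C@H](OC(C)=O)C2 | intermediate
5 | 6'-bromo-3',4'-O-(diphenylmethylene)epicatechin, bromo triol (2R,3R) | Oc1cc(O)c2c(c1)O[C@H](c1cc3OC(c4ccccc4)(c4ccccc4)Oc3cc1Br)[C@H](O)C2 | intermediate (not isolated)
6 | 3,5,7-tri-O-benzyl-6'-bromo-3',4'-O-(diphenylmethylene)epicatechin, (2R,3R)-3,5,7-tris(benzyloxy)-2-(6-bromo-2,2-diphenyl-1,3-benzodioxol-5-yl)chromane | c1ccccc1COc1cc(OCc2ccccc2)c2c(c1)O[C@H](c1cc3OC(c4ccccc4)(c4ccccc4)Oc3cc1Br)[C@H](OCc1ccccc1)C2 | intermediate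
7 | 3,5,7-tri-O-benzyl-3',4'-O-(diphenylmethylene)epicatechin-6'-boronic acid pinacol ester (2R,3R) | c1ccccc1COc1cc(OCc2ccccc2)c2c(c1)O[C@H](c1cc3OC(c4ccccc4)(c4ccccc4)Oc3cc1B1OC(C)(C)C(C)(C)O1)[C@H](OCc1ccccc1)C2 | intermediate
8 | 3,5-bis(benzyloxy)phenol | Oc1cc(OCc2ccccc2)cc(OCc2ccccc2)c1 | starting material
9 | 3,5-bis(benzyloxy)-2-iodophenol | Oc1cc(OCc2ccccc2)cc(OCc2ccccc2)c1I | intermediate
10 | 3,4-bis(benzyloxy)benzaldehyde | O=Cc1ccc(OCc2ccccc2)c(OCc2ccccc2)c1 | starting material
11 | rac-1-[3,4-bis(benzyloxy)phenyl]prop-2-en-1-ol | C=CC(O)c1ccc(OCc2ccccc2)c(OCc2ccccc2)c1 | intermediate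
12 | (S)-[3,4-bis(benzyloxy)phenyl][(2R)-oxiran-2-yl]methanol (erythro) | O[C@@H](c1ccc(OCc2ccccc2)c(OCc2ccccc2)c1)[C@H]1CO1 | intermediate
13 | (2R)-2-{(R)-[3,4-bis(benzyloxy)phenyl][3,5-bis(benzyloxy)-2-iodophenoxy]methyl}oxirane (threo) | Ic1c(OCc2ccccc2)cc(OCc2ccccc2)cc1O[C@H](c1ccc(OCc2ccccc2)c(OCc2ccccc2)c1)[C@H]1CO1 | intermediate
14 | biaryl ether epoxide: 13 with the iodine replaced by C6' of the upper unit of 7 (upper 2R,3R; ether carbon R; oxirane carbon R) | c1ccccc1COc1cc(OCc2ccccc2)c2c(c1)O[C@H](c1cc3OC(c4ccccc4)(c4ccccc4)Oc3cc1-c1c(OCc3ccccc3)cc(OCc3ccccc3)cc1O[C@H](c1ccc(OCc3ccccc3)c(OCc3ccccc3)c1)[C@H]1CO1)[C@H](OCc1ccccc1)C2 | intermediate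
15 | protected dimer: hepta-O-benzyl diphenylmethylene ketal of the target with free lower 3-OH (both units 2R,3R) | c1ccccc1COc1cc(OCc2ccccc2)c2c(c1)O[C@H](c1cc3OC(c4ccccc4)(c4ccccc4)Oc3cc1-c1c(OCc3ccccc3)cc(OCc3ccccc3)c5c1O[C@H](c1ccc(OCc3ccccc3)c(OCc3ccccc3)c1)[C@H](O)C5)[C@H](OCc1ccccc1)C2 | intermediate
16 | target CNP0353739.3, epicatechin-(6'→8)-epicatechin (both units 2R,3R) | Oc1cc(O)c2c(c1)O[C@H](c1cc(O)c(O)cc1-c1c(O)cc(O)c3c1O[C@H](c1ccc(O)c(O)c1)[C@H](O)C3)[C@H](O)C2 | target

Total step count: 12.
Longest linear sequence: 8 steps (steps 1, 2, 3, 4, 5, 10, 11, 12).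

Steps most likely to fail

Step 11 (key step). What may go wrong: ionisation of the doubly activated benzylic C2–O1 ether bond by the Lewis acid (loss of the C2 configuration or cleavage of the ether), 5-exo opening at C3, or hydride-shift rearrangement of the epoxide to an aldehyde. Fallback: the same ring is closed through the O1–C2 bond instead of the C4–C4a bond. It sets out from 8: double iodination (NIS, 2.1 equiv, CH2Cl2) gives 3,5-bis(benzyloxy)-2,6-diiodophenol F1. Suzuki coupling of F1 (2 equiv, to hold the coupling at the mono stage) with boronate 7 (Pd(OAc)2, SPhos, K3PO4) gives the biaryl iodophenol F2. Deprotonation with MeMgCl, iodine–magnesium exchange with iPrMgCl·LiCl and CuI-catalysed opening of the magnesium alkoxide of epoxy alcohol 12 at its terminal carbon give the erythro (1S,2R) triol F3. An intramolecular Mitsunobu reaction (PPh3, DIAD, THF) then lets the phenol displace the benzylic hydroxyl with inversion, which from the erythro diol gives the 2R,3R pyran ring and comes back to the route at 15.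

Step 3. What may go wrong: poor ring selectivity, that is competing bromination of ring A at C6 or C8, because acetoxy groups deactivate only moderately. Fallback: ring A is deactivated more strongly by sulfonylation. It sets out from 2: TsCl and K2CO3 in acetone sulfonylate only the two phenols and give the 5,7-di-O-tosyl ketal F4. NBS in MeCN brominates C6' to give the bromo ditosylate F5. KOH in MeOH–THF at 60 °C cleaves the aryl tosylates and comes back to the route at 5, which is benzylated as in step 4.

Step 10. What may go wrong: slow transmetalation at the tri-ortho-substituted axis, so that protodeboronation of 7 and base-induced opening of the epoxide take over. Fallback: the order of the two bond formations is reversed. It sets out from 9: Suzuki coupling of the free iodophenol with 7 (same catalyst, no epoxide present, smaller ortho group) gives the biaryl phenol F6. Mitsunobu etherification of F6 with epoxy alcohol 12 (PPh3, DIAD, inversion at the benzylic carbon) comes back to the route at 14.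

Further compounds
F1 | step 11 | 3,5-bis(benzyloxy)-2,6-diiodophenol | Oc1c(I)c(OCc2ccccc2)cc(OCc2ccccc2)c1I
F2 | step 11 | biaryl iodophenol: 2-hydroxy-3-iodo-4,6-bis(benzyloxy)phenyl group at C6' of the protected upper unit (2R,3R) | c1ccccc1COc1cc(OCc2ccccc2)c2c(c1)O[C@H](c1cc3OC(c4ccccc4)(c4ccccc4)Oc3cc1-c1c(OCc3ccccc3)cc(OCc3ccccc3)c(I)c1O)[C@H](OCc1ccccc1)C2
F3 | step 11 | erythro triol: F2 with the iodine replaced by a (2R,3S)-3-[3,4-bis(benzyloxy)phenyl]-2,3-dihydroxypropyl chain | c1ccccc1COc1cc(OCc2ccccc2)c2c(c1)O[C@H](c1cc3OC(c4ccccc4)(c4ccccc4)Oc3cc1-c1c(OCc3ccccc3)cc(OCc3ccccc3)c(C[C@@H](O)[C@@H](O)c3ccc(OCc5ccccc5)c(OCc5ccccc5)c3)c1O)[C@H](OCc1ccccc1)C2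
F4 | step 3 | 5,7-di-O-tosyl-3',4'-O-(diphenylmethylene)epicatechin (2R,3R) | Cc1ccc(cc1)S(=O)(=O)Oc1cc(OS(=O)(=O)c2ccc(C)cc2)c2c(c1)O[C@H](c1ccc3OC(c4ccccc4)(c4ccccc4)Oc3c1)[C@H](O)C2
F5 | step 3 | 6'-bromo-5,7-di-O-tosyl-3',4'-O-(diphenylmethylene)epicatechin (2R,3R) | Cc1ccc(cc1)S(=O)(=O)Oc1cc(OS(=O)(=O)c2ccc(C)cc2)c2c(c1)O[C@H](c1cc3OC(c4ccccc4)(c4ccccc4)Oc3cc1Br)[C@H](O)C2
F6 | step 10 | biaryl phenol: 2-hydroxy-4,6-bis(benzyloxy)phenyl group at C6' of the protected upper unit (2R,3R) | c1ccccc1COc1cc(OCc2ccccc2)c2c(c1)O[C@H](c1cc3OC(c4ccccc4)(c4ccccc4)Oc3cc1-c1c(OCc3ccccc3)cc(OCc3ccccc3)cc1O)[C@H](OCc1ccccc1)C2
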